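**Retrosynthetic overview**
- The N-oxide comes from pyridine 14 by N-oxidation, and the C5 stereocentre from asymmetric hydrogenation of the C5=C6 alkene 13.
- The C5–side-chain bond comes from Negishi coupling of enol triflate 10 (from ketone 8) with (5-phenylpentyl)zinc bromide 12.
- Key disconnection C8–C8a: ketone 8 comes from cyclobutanol 7 by oxidative ring opening and radical reclosure. This rests on C8a being the only hydrogen-bearing carbon of the pyridine ring (α to N1, next to C4a), and on C5–C6–C7–C8 being a four-carbon chain that maps onto a cyclobutanol mounted on C4a.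
- Cyclobutanol 7 comes from bromopyridine 4 and cyclobutanone; 4 comes from pyridone 1 by bromination, chlorination and methoxylation.
- Ring order: the pyridine ring (ring A) is bought; the carbocycle (ring B) is closed in step 5.

Key step: step 5

Assumption: CIP analysis of the given SMILES (C4a > C6 > side-chain C1' > H) gives the C5 configuration as R, and this is the enantiomer aimed at.

**Route**

Step 1
Reactants: 1 3-methoxy-2-methyl-1H-pyridin-4-one
Product: 2 5-bromo-3-methoxy-2-methyl-1H-pyridin-4-one
Conditions: NBS (1.05 equiv), DMF, 0 °C to rt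
Reagents that add atoms: N-bromosuccinimide, O=C1CCC(=O)N1Br
Why: Electrophilic aromatic bromination of the 4-pyridone goes to C5, the only free carbon next to the carbonyl, because C3 already carries the methoxy group.

Step 2
Reactants: 2 5-bromo-3-methoxy-2-methyl-1H-pyridin-4-one
Product: 3 5-bromo-4-chloro-3-methoxy-2-methylpyridine
Conditions: POCl3 (neat), 100 °C; ice, aq Na2CO3
Reagents that add atoms: phosphoryl chloride, O=P(Cl)(Cl)Cl
Why: Deoxychlorination of the pyridone through its dichlorophosphate is the standard entry to 4-chloropyridines and should leave the bromide and the methyl ether untouched.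

Step 3
Reactants: 3 5-bromo-4-chloro-3-methoxy-2-methylpyridine
Product: 4 5-bromo-3,4-dimethoxy-2-methylpyridine
Conditions: NaOMe (2 equiv), MeOH, reflux (DMSO co-solvent, 70 °C, if slow)
Reagents that add atoms: sodium methoxide, [Na+].[O-]C
Why: Nucleophilic aromatic substitution (addition–elimination) by methoxide should occur at C4, para to the ring nitrogen and inductively activated by the neighbouring bromine, while the C5 bromide, meta to nitrogen, is not displaced.

Step 4
Reactants: 4 5-bromo-3,4-dimethoxy-2-methylpyridine; 5 cyclobutanone
Product: 7 1-(4,5-dimethoxy-6-methylpyridin-3-yl)cyclobutan-1-ol, via (4,5-dimethoxy-6-methylpyridin-3-yl)lithium 6 (not isolated)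
Conditions: n-BuLi (1.05 equiv), THF, −78 °C, 15 min; then 5 (1.2 equiv), −78 to 0 °C; aq NH4Cl
Reagents that add atoms: n-butyllithium, [Li]CCCC (supplies the lithium of 6; none of its atoms remain in 7)
Why: Bromine–lithium exchange at −78 °C should outrun deprotonation of the 2-methyl group and addition of n-BuLi to the ring, and the methoxy-flanked 3-pyridyllithium then undergoes 1,2-addition to the strained carbonyl of cyclobutanone.

Step 5
Reactants: 7 1-(4,5-dimethoxy-6-methylpyridin-3-yl)cyclobutan-1-ol
Product: 8 3,4-dimethoxy-2-methyl-7,8-dihydro-6H-quinolin-5-one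
Conditions: AgNO3 (20 mol %), K2S2O8 (3 equiv), TFA (1.5 equiv), MeCN/H2O (1:1), 50 °C; aq NaHCO3
Reagents that add atoms: none
Why: K2S2O8 oxidises AgNO3 to divalent silver, which turns the tertiary cyclobutanol O–H into an alkoxy radical; strain-driven β-scission then opens the four-membered ring to the pyridyl ketone (future C5) carrying a primary radical on the chain end (future C8). This nucleophilic radical adds to the TFA-protonated pyridine at its unsubstituted α-carbon (future C8a) in a polarity-matched intramolecular Minisci addition, and oxidation with loss of a proton restores the aromatic ring. The closest known reaction type is the AgNO3/K2S2O8 (or Mn(OAc)3) oxidative ring expansion of 1-arylcyclobutanols to 1-tetralones, together with ring-opening Minisci alkylation of heteroarenes by cycloalkanols. The carbocycle closes as a six-membered ring by ortho attack, formally 6-exo-trig on the C8a=N1 bond of the pyridinium, forming C8–C8a; no stereocentre is created. The selectivity needed is C8a against ipso attack at the methoxy-bearing C4; it is secured because C8a is the only ring carbon bearing hydrogen and is activated both by the adjacent N–H+ and by the new ortho acyl group, whereas attack at C4 is blocked, disfavoured electronically and cannot rearomatise.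

Step 6
Reactants: 8 3,4-dimethoxy-2-methyl-7,8-dihydro-6H-quinolin-5-one
Product: 10 3,4-dimethoxy-2-methyl-7,8-dihydroquinolin-5-yl trifluoromethanesulfonate, via potassium 3,4-dimethoxy-2-methyl-7,8-dihydroquinolin-5-olate 9 (not isolated)
Conditions: KN(SiMe3)2 (1.1 equiv), THF, −78 °C; then PhNTf2 (1.15 equiv), −78 to 0 °C
Reagents that add atoms: potassium hexamethyldisilazide, C[Si](C)(C)[N-][Si](C)(C)C.[K+] (supplies the potassium of 9 only); N-phenylbis(trifluoromethanesulfonimide), O=S(=O)(N(c1ccccc1)S(=O)(=O)C(F)(F)F)C(F)(F)F
Why: Kinetic deprotonation by the hindered amide base should remove the C6 proton α to the ketone rather than the less acidic picolyl-type C8–H or 2-CH3 protons, and O-sulfonylation of the enolate gives the enol triflate (enol triflate formation).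

Step 7
Reactants: 11 (5-bromopentyl)benzene
Product: 12 (5-phenylpentyl)zinc bromide (THF solution with LiCl, used directly in step 8)
Conditions: Zn dust (activated with cat. 1,2-dibromoethane and TMSCl), LiCl, THF, 50 °C
Reagents that add atoms: zinc, [Zn]
Why: Direct insertion of LiCl-activated zinc into a primary alkyl bromide (Knochel conditions) gives the alkylzinc halide without touching the phenyl ring.

Step 8
Reactants: 10 3,4-dimethoxy-2-methyl-7,8-dihydroquinolin-5-yl trifluoromethanesulfonate; 12 (5-phenylpentyl)zinc bromide
Product: 13 3,4-dimethoxy-2-methyl-5-(5-phenylpentyl)-7,8-dihydroquinoline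
Conditions: PdCl2(dppf) (5 mol %), THF, 50 °C, under argon
Reagents that add atoms: none
Why: Negishi coupling: the enol triflate adds oxidatively to zerovalent palladium formed in situ, the primary alkylzinc transmetalates, and the wide-bite-angle dppf ligand favours reductive elimination over β-hydride elimination.

Step 9
Reactants: 13 3,4-dimethoxy-2-methyl-5-(5-phenylpentyl)-7,8-dihydroquinoline
Product: 14 (5R)-3,4-dimethoxy-2-methyl-5-(5-phenylpentyl)-5,6,7,8-tetrahydroquinoline
Conditions: [Ir(cod)(L*)]BArF (2 mol %; L* = chiral phosphinite–oxazoline N,P ligand of the ThrePHOX type), H2 (50 bar), CH2Cl2, rt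
Reagents that add atoms: none
Why: Iridium-catalysed asymmetric hydrogenation of an unfunctionalised trisubstituted cyclic aryl alkene (the 1-alkyl-3,4-dihydronaphthalene class) delivers hydrogen to one face of C5=C6 under catalyst control, so the ligand antipode that gives 5R is chosen and its sense confirmed by chiral analysis on the first run; the pyridine nitrogen, flanked by the 2-methyl group and C8, should bind the metal only weakly.

Step 10
Reactants: 14 (5R)-3,4-dimethoxy-2-methyl-5-(5-phenylpentyl)-5,6,7,8-tetrahydroquinoline
Product: 15 (5R)-3,4-dimethoxy-2-methyl-5-(5-phenylpentyl)-5,6,7,8-tetrahydroquinoline 1-oxide (target)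
Conditions: mCPBA (1.2 equiv), CH2Cl2, 0 °C to rt; aq Na2S2O3/NaHCO3 wash
Reagents that add atoms: meta-chloroperoxybenzoic acid, O=C(OO)c1cccc(Cl)c1
Why: Electrophilic N-oxidation of the pyridine by the peracid; the ethers, the saturated carbocycle and the phenyl ring are inert and the C5 stereocentre is not involved.

**Compound list**
1 | 3-methoxy-2-methyl-1H-pyridin-4-one | COc1c(C)[nH]ccc1=O | starting material
2 | 5-bromo-3-methoxy-2-methyl-1H-pyridin-4-one | COc1c(C)[nH]cc(Br)c1=O | intermediate
3 | 5-bromo-4-chloro-3-methoxy-2-methylpyridine | COc1c(C)ncc(Br)c1Cl | intermediate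
4 | 5-bromo-3,4-dimethoxy-2-methylpyridine | COc1c(OC)c(C)ncc1Br | intermediate
5 | cyclobutanone | O=C1CCC1 | starting material
6 | (4,5-dimethoxy-6-methylpyridin-3-yl)lithium | [Li]c1cnc(C)c(OC)c1OC | intermediate (not isolated)
7 | 1-(4,5-dimethoxy-6-methylpyridin-3-yl)cyclobutan-1-ol | COc1c(OC)c(C)ncc1C1(O)CCC1 | intermediate
8 | 3,4-dimethoxy-2-methyl-7,8-dihydro-6H-quinolin-5-one | COc1c(OC)c(C)nc2c1C(=O)CCC2 | intermediate
9 | potassium 3,4-dimethoxy-2-methyl-7,8-dihydroquinolin-5-olate | COc1c(OC)c(C)nc2c1C([O-])=CCC2.[K+] | intermediate (not isolated)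
10 | 3,4-dimethoxy-2-methyl-7,8-dihydroquinolin-5-yl trifluoromethanesulfonate | COc1c(OC)c(C)nc2c1C(OS(=O)(=O)C(F)(F)F)=CCC2 | intermediate
11 | (5-bromopentyl)benzene | BrCCCCCc1ccccc1 | starting material
12 | (5-phenylpentyl)zinc bromide | Br[Zn]CCCCCc1ccccc1 | intermediate
13 | 3,4-dimethoxy-2-methyl-5-(5-phenylpentyl)-7,8-dihydroquinoline | COc1c(OC)c(C)nc2c1C(CCCCCc1ccccc1)=CCC2 | intermediate
14 | (5R)-3,4-dimethoxy-2-methyl-5-(5-phenylpentyl)-5,6,7,8-tetrahydroquinoline | COc1c(OC)c(C)nc2c1[C@H](CCCCCc1ccccc1)CCC2 | intermediate
15 | (5R)-3,4-dimethoxy-2-methyl-5-(5-phenylpentyl)-5,6,7,8-tetrahydroquinoline 1-oxide | COc1c(OC)c(C)[n+]([O-])c2c1[C@H](CCCCCc1ccccc1)CCC2 | target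

**Step count**
Total steps: 10. Longest linear sequence: 9 (steps 1–6, 8, 9, 10); step 7 is a one-step side branch.

**Steps most likely to fail**

Step 5. After ring opening, the primary radical may be quenched by hydrogen abstraction or oxidised at the chain end before it closes onto the pyridinium, or the electron-rich dimethoxypyridine may be degraded by the oxidant. The fallback sets out from bromopyridine 4 and comes back at ketone 8; it makes the radical step intermolecular and closes the ring by an ionic acylation. Decarboxylative Minisci alkylation of 4 with methyl hydrogen glutarate (AgNO3 cat., K2S2O8, TFA, MeCN/H2O, 60 °C) should place the 3-(methoxycarbonyl)propyl radical on C6, the only free ring position, giving methyl 4-(3-bromo-4,5-dimethoxy-6-methylpyridin-2-yl)butanoate F1. Saponification (LiOH, THF/H2O) should give 4-(3-bromo-4,5-dimethoxy-6-methylpyridin-2-yl)butanoic acid F2. Parham cycliacylation (n-BuLi, 2.2 equiv, THF, −100 to −78 °C), in which the aryllithium from bromine–lithium exchange attacks the lithium carboxylate, should then close the carbocycle to 8.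

Step 9. Binding of the pyridine nitrogen to the cationic iridium centre may stall hydrogen uptake, and the peri methoxy group at C4 may erode facial discrimination at C5=C6. The fallback sets out from alkene 13 and comes back at 14; it replaces asymmetric catalysis by resolution. Hydrogenation over Pd/C (H2, 1 atm, EtOAc, rt) should give racemic 3,4-dimethoxy-2-methyl-5-(5-phenylpentyl)-5,6,7,8-tetrahydroquinoline F3, which is separated by preparative chiral SFC into 14 and (5S)-3,4-dimethoxy-2-methyl-5-(5-phenylpentyl)-5,6,7,8-tetrahydroquinoline F4, the latter being set aside.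

Step 8. Oxidative addition at the peri-hindered C5 triflate may be slow, and β-hydride elimination from the alkylpalladium intermediate may reduce the triflate instead of coupling it. The fallback sets out from ketone 8 and bromide 11 and comes back at alkene 13; it replaces cross-coupling by carbonyl addition and dehydration, bypassing steps 6 to 8. Bromide 11 with Mg turnings in THF should give (5-phenylpentyl)magnesium bromide F5. Its addition to 8 in the presence of anhydrous CeCl3 (THF, −78 to 0 °C, to suppress enolisation) should give 3,4-dimethoxy-2-methyl-5-(5-phenylpentyl)-5,6,7,8-tetrahydroquinolin-5-ol F6. Acid-catalysed dehydration (TsOH·H2O, toluene, reflux, Dean–Stark) should give the endocyclic, pyridine-conjugated alkene 13, the exocyclic isomer being disfavoured by strain against the C4 methoxy group.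

**Further compounds**
F1 | step 5 | methyl 4-(3-bromo-4,5-dimethoxy-6-methylpyridin-2-yl)butanoate | COC(=O)CCCc1nc(C)c(OC)c(OC)c1Br
F2 | step 5 | 4-(3-bromo-4,5-dimethoxy-6-methylpyridin-2-yl)butanoic acid | OC(=O)CCCc1nc(C)c(OC)c(OC)c1Br
F3 | step 9 | rac-3,4-dimethoxy-2-methyl-5-(5-phenylpentyl)-5,6,7,8-tetrahydroquinoline | COc1c(OC)c(C)nc2c1C(CCCCCc1ccccc1)CCC2
F4 | step 9 | (5S)-3,4-dimethoxy-2-methyl-5-(5-phenylpentyl)-5,6,7,8-tetrahydroquinoline | COc1c(OC)c(C)nc2c1[C@@H](CCCCCc1ccccc1)CCC2
F5 | step 8 | (5-phenylpentyl)magnesium bromide | Br[Mg]CCCCCc1ccccc1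
F6 | step 8 | 3,4-dimethoxy-2-methyl-5-(5-phenylpentyl)-5,6,7,8-tetrahydroquinolin-5-ol | COc1c(OC)c(C)nc2c1C(O)(CCCCCc1ccccc1)CCC2
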